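**Strategy.** Ring A (C1–C5, C10; labdane numbering) is annulated onto an enantiopure, fully substituted ring B. The C18 carbinol and the C6 carbinol are 1,4-related through C4–C5, a latent 1,4-dicarbonyl, so the polarity-mismatched C4–C5 bond is made by radical chemistry. In one photoredox operation a primary C2 radical, released from a redox-active ester on the C10 side arm, adds to C3 of methacrolein. The resulting C4 radical closes ring A onto C5 of the ring-B C5=C6 enol acetate, and oxidation of the C6 radical unveils the C6 ketone. The precursor is a monocyclic enol acetate carrying the complete side chain; the step creates the quaternary C4 stereocentre and the ring fusion.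

Key step: step 9

Remark: labdane numbering is used throughout (ring A C1–C5, C10; ring B C5–C10; side chain C11–C16; C17 on C8; C18 the oxygenated carbon and C19 the methyl on C4; C20 the methyl on C10).

Assumption: the (R)-configured diarylprolinol silyl ether is taken to give the (S)-enone 4 (attack on the iminium face away from the diarylmethyl group); if the sense is opposite, its enantiomer is used.

Step 1
Reactants: 1 (E)-but-2-enal; 2 tert-butyl 3-oxobutanoate
Product: 4 (S)-5-methylcyclohex-2-en-1-one, via Michael adduct 3 (not isolated)
Conditions: (R)-2-{bis[3,5-bis(trifluoromethyl)phenyl](trimethylsilyloxy)methyl}pyrrolidine (10 mol %), neat, rt; then TsOH·H2O (20 mol %), toluene, 80 °C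
Reagents that add atoms: none
Why: Iminium-catalysed asymmetric Michael addition sets the methyl-bearing centre (future C8) by attack on the unshielded face of the E-iminium ion, and acid then drives intramolecular aldol condensation, tert-butyl ester cleavage and decarboxylation (organocatalytic Robinson-type annulation).

Step 2
Reactants: 4 (S)-5-methylcyclohex-2-en-1-one; 5 2-(2-bromoethyl)-2-methyl-1,3-dioxolane
Product: 6 (5S,6R)-5-methyl-6-[2-(2-methyl-1,3-dioxolan-2-yl)ethyl]cyclohex-2-en-1-one
Conditions: LiN(iPr)2, THF, −78 °C; then 5, DMPU, −78 → 0 °C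
Reagents that add atoms: none
Why: Kinetic α′-deprotonation gives the cross-conjugated lithium enolate, and its SN2 alkylation should occur anti to the adjacent methyl group, setting C9 trans to the C8 methyl (enolate alkylation; trans is also the thermodynamic isomer).

Step 3
Reactants: 6 trans-alkylated enone; 7 (3-bromopropoxy)(tert-butyl)dimethylsilane
Product: 9 tertiary allylic alcohol (C10 carbinol bearing the 3-silyloxypropyl arm; carbinol epimers), via Grignard reagent 8 (not isolated)
Conditions: Mg, THF, rt (7 to 8); CeCl3 (anhydrous), THF, −78 °C; then 6, −78 → 0 °C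
Reagents that add atoms: none
Why: Grignard formation and cerium-mediated 1,2-addition to the enone carbonyl install the three-carbon arm (C1, C2 and a carbon later lost as CO2); the carbinol centre disappears in step 4, so its configuration does not matter.

Step 4
Reactants: 9 tertiary allylic alcohol
Product: 11 (4R,5S)-3-[3-(tert-butyldimethylsilyloxy)propyl]-5-methyl-4-(3-oxobutyl)cyclohex-2-en-1-one, via ketal enone 10 (not isolated)
Conditions: (C5H5NH)[CrO3Cl] (pyridinium chlorochromate), NaOAc, CH2Cl2, rt; then pyridinium p-toluenesulfonate (cat.), acetone–H2O, rt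
Reagents that add atoms: pyridinium chlorochromate, [O-][Cr](=O)(=O)Cl.c1cc[nH+]cc1 (C6 ketone oxygen); water, O (side-chain ketone oxygen)
Why: Dauben–Babler oxidative 1,3-transposition ([3,3] shift of the tertiary allylic chromate ester, then oxidation) moves the oxygen to C6 and the alkene to C5=C10, and mild acid then cleaves the ketone-derived dioxolane while the primary silyl ether survives; no stereocentre is touched.

Step 5
Reactants: 11 enone methyl ketone
Product: 12 methyl (2E)-5-{(1R,6S)-2-[3-(tert-butyldimethylsilyloxy)propyl]-6-methyl-4-oxocyclohex-2-en-1-yl}-3-methylpent-2-enoate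
Conditions: (MeO)2P(O)CH2CO2Me, NaH, THF, 0 °C → rt
Reagents that add atoms: trimethyl phosphonoacetate, COC(=O)CP(=O)(OC)OC
Why: Horner–Wadsworth–Emmons olefination of the unhindered methyl ketone (the conjugated, β,β-disubstituted ring ketone should react far more slowly) should give mainly the (E)-enoate, with the ester anti to the larger alkyl branch; the minor (Z)-isomer is removed by chromatography.

Step 6
Reactants: 12 enone with complete side chain
Product: 14 ring-B C5=C6 enol acetate (C10 now quaternary: new methyl cis to the C9 side chain; silyloxypropyl arm trans to it), via lithium enolate 13 (not isolated)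
Conditions: CuI, MeLi (2 equiv), Et2O, 0 °C (forms LiCuMe2); 12, −40 → 0 °C; then Ac2O, 0 °C → rt
Reagents that add atoms: methyllithium, [Li]C (delivered as LiCuMe2); acetic anhydride, CC(=O)OC(C)=O
Why: Cuprate 1,4-addition creates quaternary C10: axial attack on the half-chair with the C8 methyl and C9 side chain equatorial should occur anti to the C8 methyl (the 1,3-trans rule of 5-substituted cyclohexenones), placing the new methyl cis to the C9 side chain, and O-acetylation of the regiodefined lithium enolate fixes the C5=C6 enol acetate.

Step 7
Reactants: 14 enol acetate silyl ether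
Product: 16 carboxylic acid (arm now CH2CH2CO2H on C10), via primary alcohol 15 (not isolated)
Conditions: HF·pyridine, THF, 0 °C → rt; then TEMPO (cat.), PhI(OAc)2, MeCN–H2O, rt
Reagents that add atoms: water, O
Why: Fluoride removes the primary silyl ether and the nitroxyl/PhI(OAc)2 oxidation takes the alcohol through the aldehyde hydrate to the acid under conditions that should spare the enol acetate and the enoate; no stereocentre is affected.

Step 8
Reactants: 16 carboxylic acid
Product: 17 N-acyloxyphthalimide (redox-active ester) of 16
Conditions: N-hydroxyphthalimide, N,N'-diisopropylcarbodiimide, DMAP (cat.), CH2Cl2, rt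
Reagents that add atoms: N-hydroxyphthalimide, ON1C(=O)c2ccccc2C1=O
Why: Carbodiimide (Steglich-type) esterification gives the redox-active ester that serves as the C2 radical precursor.

Step 9
Reactants: 17 redox-active ester; 18 2-methylprop-2-enal (methacrolein)
Product: 19 cis-fused decalin keto aldehyde (C6 ketone; C4 bears CHO and a methyl that is cis to the C10 methyl; H5 cis to the C10 methyl)
Conditions: Ir(ppy)3 [tris(2-phenylpyridinato)iridium] (1 mol %), 18 (3 equiv), MeCN (degassed, 0.05 M), blue LEDs (450 nm), rt
Reagents that add atoms: none
Why: Proposed new method: excited Ir(ppy)3 reduces the N-acyloxyphthalimide, which loses CO2 and phthalimide anion to give the primary C2 radical; this nucleophilic radical adds to the CH2 terminus (C3) of methacrolein, the electrophilic tertiary α-formyl C4 radical attacks C5 of the electron-rich C5=C6 enol acetate, and the α-acetoxy C6 radical is oxidised by the oxidised iridium photocatalyst and passes its acetyl group to phthalimide anion, unveiling the C6 ketone in a redox-neutral cycle. The closest known reaction types are the photoredox decarboxylative Giese addition of redox-active esters and the radical–polar crossover α-alkylation of enol acetates and silyl enol ethers by electron-poor radicals; merging them into an annulation is the new element. Ring A closes in the 6-exo-trig mode, C4 attacking the face of C5 anti to the pseudo-axial C10 methyl (ring B should be held as the half-chair with the C8 methyl, the C9 side chain and the C10 arm all equatorial), which should give the cis-fused C5 epimer; this is harmless because C5 is α to the new ketone and is equilibrated in step 10. The quaternary C4 centre is controlled by the orientation of the planar radical: only the slim formyl group should fit the concave position over ring B, so the methyl points outward and ends cis to the C10 methyl. The step needs chemoselectivity (Giese addition before any other fate of the C2 radical, ring closure before oligomerisation) and this C4 orientation; the first is secured by polarity matching at each stage and by the absence of any 5- or 6-exo acceptor for the C2 radical, the second by the conformational lock of ring B.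

Step 10
Reactants: 19 cis-fused keto aldehyde
Product: 21 trans-fused keto dimethyl acetal (H5 trans to the C10 methyl; C4 methyl axial and cis to the C10 methyl; CH(OMe)2 equatorial), via cis-fused keto acetal 20 (not isolated)
Conditions: HC(OMe)3, MeOH, camphorsulfonic acid (cat.), 40 °C; then NaOMe (excess), MeOH, 50 °C
Reagents that add atoms: trimethyl orthoformate, COC(OC)OC
Why: The neopentyl aldehyde is acetalised chemoselectively (the C6 ketone between C5 and C7 is too hindered), and acid followed by methoxide epimerises C5, α to the ketone, to the trans-decalin, which should be strongly preferred because the cis isomer would hold the dimethoxymethyl group in the concave space over ring B.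

Step 11
Reactants: 21 trans-fused keto acetal
Product: 23 Δ7-6-one dimethyl acetal (C7=C8 enone), via silyl enol ether 22 (not isolated)
Conditions: LiN(SiMe3)2, Me3SiCl, THF, −78 °C; then Pd(OAc)2, MeCN, rt
Reagents that add atoms: none
Why: Saegusa–Ito dehydrogenation: enolisation can only proceed toward C7 (C5–H lies between two quaternary carbons), and β-hydride elimination from the divalent palladium enolate gives the C7=C8 enone, deliberately erasing the C8 relay stereocentre.

Step 12
Reactants: 23 enone acetal
Product: 24 C6 allylic alcohol dimethyl acetal (OH expected axial, cis to the C10 and C4 methyl groups, i.e. the C6 epimer of the target pattern)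
Conditions: NaBH4, CeCl3·7H2O, MeOH, −78 → 0 °C
Reagents that add atoms: none
Why: Luche 1,2-reduction; hydride should arrive on the face opposite the two axial methyl groups, giving mainly the axial C6 alcohol, whose configuration is corrected in step 13 (either C6 epimer converges there).

Step 13
Reactants: 24 allylic alcohol acetal
Product: 26 methyl (13E)-6,18-dihydroxylabda-7,13-dien-15-oate in the enantiomeric form given (target), via lactol 25 (not isolated)
Conditions: 1 M HCl, THF–H2O, rt; extractive work-up; then NaBH4, MeOH, 0 °C
Reagents that add atoms: water, O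
Why: Aqueous acid unmasks the aldehyde and ionises the strained axial allylic alcohol to the C6–C7–C8 allyl cation (SN1 allylic substitution), which is recaptured at C6 on the open face by the neighbouring C18 aldehyde hydrate to give the five-membered lactol, possible only with the C6–O bond cis to C18 (the equatorial C6 oxygen of the target); NaBH4 then reduces the lactol through its hydroxy aldehyde form and leaves the conjugated ester.

**Compound list**

1 | (E)-but-2-enal (crotonaldehyde) | C/C=C/C=O | starting material
2 | tert-butyl 3-oxobutanoate | CC(=O)CC(=O)OC(C)(C)C | starting material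
3 | tert-butyl (3S)-2-acetyl-3-methyl-5-oxopentanoate (Michael adduct, C2 epimers) | CC(=O)C(C(=O)OC(C)(C)C)[C@@H](C)CC=O | intermediate
4 | (S)-5-methylcyclohex-2-en-1-one | C[C@H]1CC=CC(=O)C1 | intermediate
5 | 2-(2-bromoethyl)-2-methyl-1,3-dioxolane | CC1(CCBr)OCCO1 | starting material
6 | (5S,6R)-5-methyl-6-[2-(2-methyl-1,3-dioxolan-2-yl)ethyl]cyclohex-2-en-1-one | CC1(CC[C@@H]2[C@@H](C)CC=CC2=O)OCCO1 | intermediate
7 | (3-bromopropoxy)(tert-butyl)dimethylsilane | BrCCCO[Si](C)(C)C(C)(C)C | starting material
8 | [3-(tert-butyldimethylsilyloxy)propyl]magnesium bromide | Br[Mg]CCCO[Si](C)(C)C(C)(C)C | intermediate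
9 | (5S,6R)-1-[3-(tert-butyldimethylsilyloxy)propyl]-5-methyl-6-[2-(2-methyl-1,3-dioxolan-2-yl)ethyl]cyclohex-2-en-1-ol (C1 epimers) | CC1(CC[C@@H]2[C@@H](C)CC=CC2(O)CCCO[Si](C)(C)C(C)(C)C)OCCO1 | intermediate
10 | (4R,5S)-3-[3-(tert-butyldimethylsilyloxy)propyl]-5-methyl-4-[2-(2-methyl-1,3-dioxolan-2-yl)ethyl]cyclohex-2-en-1-one | CC1(CC[C@@H]2[C@@H](C)CC(=O)C=C2CCCO[Si](C)(C)C(C)(C)C)OCCO1 | intermediate
11 | (4R,5S)-3-[3-(tert-butyldimethylsilyloxy)propyl]-5-methyl-4-(3-oxobutyl)cyclohex-2-en-1-one | CC(=O)CC[C@@H]1[C@@H](C)CC(=O)C=C1CCCO[Si](C)(C)C(C)(C)C | intermediate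
12 | methyl (2E)-5-{(1R,6S)-2-[3-(tert-butyldimethylsilyloxy)propyl]-6-methyl-4-oxocyclohex-2-en-1-yl}-3-methylpent-2-enoate | COC(=O)/C=C(\C)CC[C@@H]1[C@@H](C)CC(=O)C=C1CCCO[Si](C)(C)C(C)(C)C | intermediate
13 | lithium C5=C6 enolate of the methyl conjugate adduct of 12 | COC(=O)/C=C(\C)CC[C@@H]1[C@@H](C)CC(O[Li])=C[C@@]1(C)CCCO[Si](C)(C)C(C)(C)C | intermediate
14 | ring-B C5=C6 enol acetate; C10 carries methyl (cis to C9 side chain) and the 3-(tert-butyldimethylsilyloxy)propyl arm; C8 methyl trans to C9 side chain | COC(=O)/C=C(\C)CC[C@@H]1[C@@H](C)CC(OC(C)=O)=C[C@@]1(C)CCCO[Si](C)(C)C(C)(C)C | intermediate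
15 | primary alcohol from desilylation of 14 | COC(=O)/C=C(\C)CC[C@@H]1[C@@H](C)CC(OC(C)=O)=C[C@@]1(C)CCCO | intermediate
16 | carboxylic acid (C10 arm CH2CH2CO2H), enol acetate retained | COC(=O)/C=C(\C)CC[C@@H]1[C@@H](C)CC(OC(C)=O)=C[C@@]1(C)CCC(=O)O | intermediate
17 | N-acyloxyphthalimide of 16 | COC(=O)/C=C(\C)CC[C@@H]1[C@@H](C)CC(OC(C)=O)=C[C@@]1(C)CCC(=O)ON2C(=O)c3ccccc3C2=O | intermediate
18 | 2-methylprop-2-enal (methacrolein) | CC(=C)C=O | starting material
19 | cis-fused keto aldehyde: C6 ketone, C4 with CHO and CH3 (CH3 cis to C10 CH3), H5 cis to C10 CH3, C8 CH3 trans to C9 side chain | COC(=O)/C=C(\C)CC[C@@H]1[C@@H](C)CC(=O)[C@H]2[C@@](C)(C=O)CCC[C@@]12C | intermediate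
20 | cis-fused keto dimethyl acetal (C5 epimer of 21) | COC(=O)/C=C(\C)CC[C@@H]1[C@@H](C)CC(=O)[C@H]2[C@@](C)(C(OC)OC)CCC[C@@]12C | intermediate
21 | trans-fused keto dimethyl acetal: H5 trans to C10 CH3, C4 CH3 axial, CH(OMe)2 equatorial | COC(=O)/C=C(\C)CC[C@@H]1[C@@H](C)CC(=O)[C@@H]2[C@@](C)(C(OC)OC)CCC[C@@]12C | intermediate
22 | C6 trimethylsilyl enol ether (C6=C7) of 21 | COC(=O)/C=C(\C)CC[C@@H]1[C@@H](C)C=C(O[Si](C)(C)C)[C@@H]2[C@@](C)(C(OC)OC)CCC[C@@]12C | intermediate
23 | trans-fused C7=C8 enone (6-one) dimethyl acetal | COC(=O)/C=C(\C)CC[C@@H]1C(C)=CC(=O)[C@@H]2[C@@](C)(C(OC)OC)CCC[C@@]12C | intermediate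
24 | C6 allylic alcohol dimethyl acetal, OH axial (cis to C10 and C4 methyls) | COC(=O)/C=C(\C)CC[C@@H]1C(C)=C[C@H](O)[C@@H]2[C@@](C)(C(OC)OC)CCC[C@@]12C | intermediate
25 | 18,6-lactol (C6–O–C18 bridge cis on the face opposite the axial methyls; C18 OH epimers) | COC(=O)/C=C(\C)CC[C@@H]1C(C)=C[C@@H]3[C@@H]2[C@@](C)(C(O)O3)CCC[C@@]12C | intermediate
26 | methyl (13E)-6,18-dihydroxylabda-7,13-dien-15-oate, enantiomer as specified | COC(=O)/C=C(\C)CC[C@@H]1C(C)=C[C@@H](O)[C@@H]2[C@@](C)(CO)CCC[C@@]12C | target

**Step count and risks**

Total step count: 13. Longest linear sequence: 13 steps (from 1 and 2 to 26).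

Steps most likely to fail:

1. Step 9 (Proposed new method). The tertiary α-formyl radical may be lost to oligomerisation with methacrolein or to hydrogen abstraction before it closes the congested C4–C5 bond. The C6 radical may be oxidised too slowly to turn the photocatalyst over. The radical may also add with the opposite orientation at C4. The fallback uses a known Barton decarboxylation radical chain and sets out from acid 16. Coupling with N-hydroxypyridine-2-thione (DCC, CH2Cl2, dark) gives the Barton ester F1. Visible-light photolysis of F1 with methacrolein 18 runs the same addition–cyclisation, the nucleophilic C6 radical being capped by pyridylthio transfer to give the α-acetoxy pyridyl sulfide F2. K2CO3 in aqueous methanol hydrolyses this O,S-acetal to keto aldehyde 19, where the route is rejoined.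

2. Step 13. Proton loss from the allyl cation to dienes, capture at C8, or acid-promoted carbonyl-ene closure between the freed aldehyde and the C7=C8 alkene may compete with lactol-forming capture. The fallback avoids the cation and sets out from allylic alcohol 24. Mitsunobu inversion (4-nitrobenzoic acid, PPh3, diisopropyl azodicarboxylate) gives the inverted 4-nitrobenzoate F3. Methanolysis (K2CO3, MeOH) gives the equatorial allylic alcohol acetal F4. Brief hydrolysis of the acetal (pyridinium p-toluenesulfonate, wet acetone) then gives lactol 25, where the route is rejoined before the NaBH4 reduction.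

3. Step 6. Facial selectivity may be poor: the C9 side chain biases attack toward the face syn to the C8 methyl, against the intended control, and addition to the hindered β,β-disubstituted enone may be slow. The fallback replaces substrate control by reagent control and sets out from enone 12. Copper-catalysed asymmetric conjugate addition of Me3Al (copper thiophene-2-carboxylate, Cu(O2CC4H3S), with a binaphthol-derived phosphoramidite ligand of the matching hand) gives the dimethylaluminium enolate F5. Acetylation of F5 in the flask with Ac2O returns enol acetate 14.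

Further compounds
F1 | step 9 | Barton ester (N-acyloxypyridine-2-thione) of acid 16 | COC(=O)/C=C(\C)CC[C@@H]1[C@@H](C)CC(OC(C)=O)=C[C@@]1(C)CCC(=O)ON2C=CC=CC2=S
F2 | step 9 | cis-fused C6 α-acetoxy 2-pyridyl sulfide (C6 epimers) with C18 aldehyde | COC(=O)/C=C(\C)CC[C@@H]1[C@@H](C)CC(OC(C)=O)(Sc3ccccn3)[C@H]2[C@@](C)(C=O)CCC[C@@]12C
F3 | step 13 | inverted (equatorial) C6 4-nitrobenzoate of the allylic alcohol acetal | COC(=O)/C=C(\C)CC[C@@H]1C(C)=C[C@@H](OC(=O)c3ccc(cc3)[N+](=O)[O-])[C@@H]2[C@@](C)(C(OC)OC)CCC[C@@]12C
F4 | step 13 | equatorial C6 allylic alcohol dimethyl acetal (C6 epimer of 24) | COC(=O)/C=C(\C)CC[C@@H]1C(C)=C[C@@H](O)[C@@H]2[C@@](C)(C(OC)OC)CCC[C@@]12C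
F5 | step 6 | dimethylaluminium C5=C6 enolate of the methyl conjugate adduct of 12 | COC(=O)/C=C(\C)CC[C@@H]1[C@@H](C)CC(O[Al](C)C)=C[C@@]1(C)CCCO[Si](C)(C)C(C)(C)C
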